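The target is cut at both ends of the saturated ethylene bridge: C5–Cα at the benzo ring of the chromene and Cβ–C1′ at the 4-hydroxyphenyl ring. This bridge cannot come from hydrogenation, because the pyran C3=C4 double bond and the prenyl alkene must survive. A palladium-catalysed three-component conjunctive coupling builds it directly at the saturated level: vinylboronic acid pinacol ester supplies Cα–Cβ, an aryllithium delivers C1′ to Cβ by 1,2-shift from boron, and the C5 triflate is joined to Cα. The precursor is the finished 2,2-dimethyl-7-prenyloxy-2H-chromene carrying a triflate at C5; the benzylic boron left at Cβ is afterwards exchanged for hydrogen.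

Key step: step 4

Remarks on the chemistry and assumptions

- The phenol of the migrating ring is carried as a tetrahydropyranyl acetal, not a silyl ether. Fluoride, which is needed for the later C–B protonolysis, would unmask a silyl ether to a phenoxide, and that strong donor para to Cβ would slow the carbanion-like C–B cleavage. The acetal survives fluoride and is removed with buffered acid; the bromide 9 is a catalogue compound.
- Bromine–lithium exchange with t-BuLi leaves LiBr in the flask, and free halide slows the conjunctive coupling, so KOTf is added as a halide scavenger.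
- The target is achiral. The boron-bearing carbon of 13 and the acetal carbon of 9, 11, 12, 13 and 14 are uncontrolled and both are erased before the end.
- Step 4 is a one-flask sequence (exchange, borate formation, coupling) and is counted as one step.
- Locants: Cα is the bridge carbon on C5 of the chromene, Cβ the one on C1′ of the phenol ring; prenyl means 3-methylbut-2-enyl.

Step 1
Reactants: 1 2,4,6-trihydroxybenzaldehyde; 2 1-bromo-3-methylbut-2-ene (prenyl bromide)
Product: 3 2,6-dihydroxy-4-(3-methylbut-2-enyloxy)benzaldehyde
Conditions: K2CO3 (1.1 equiv), 2 (1.0 equiv), acetone, rt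
Reagents that add atoms: none
Why: Williamson etherification, in which the 4-hydroxyl (para to the formyl group, the most acidic and the only one not chelated to the carbonyl) should be alkylated on oxygen by one equivalent of bromide and weak base while the two hydrogen-bonded ortho hydroxyls stay free.

Step 2
Reactants: 3 2,6-dihydroxy-4-(3-methylbut-2-enyloxy)benzaldehyde; 4 2-methylprop-1-enylmagnesium bromide
Product: 7 2,2-dimethyl-7-(3-methylbut-2-enyloxy)-2H-chromen-5-ol, via allylic alcohol triol 5 (not isolated), via vinyl ortho-quinone methide 6 (not isolated)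
Conditions: 4 (3.5 equiv), THF, 0 °C; aq NH4Cl; then PPTS (5 mol%), CH2Cl2, rt
Reagents that add atoms: none
Why: Grignard 1,2-addition followed by dehydrative oxa-6π electrocyclisation: two equivalents of 4 are spent as base on the phenols and the third adds to the aldehyde to give racemic 5, whose doubly ortho-oxygenated allylic benzylic alcohol should ionise under mild acid to dienone 6 (the intermediate of phenol–enal chromene annulations), and because the two ortho hydroxyls are equivalent by symmetry the ring can only close to the 5-hydroxy-7-alkoxy chromene, the carbinol centre being lost on the way.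

Step 3
Reactants: 7 2,2-dimethyl-7-(3-methylbut-2-enyloxy)-2H-chromen-5-ol
Product: 8 2,2-dimethyl-7-(3-methylbut-2-enyloxy)-2H-chromen-5-yl trifluoromethanesulfonate
Conditions: PhNTf2 (1.2 equiv), Et3N (2 equiv), DMAP (10 mol%), CH2Cl2, 0 °C → rt
Reagents that add atoms: N-phenylbis(trifluoromethanesulfonimide), O=S(=O)(N(c1ccccc1)S(=O)(=O)C(F)(F)F)C(F)(F)F
Why: Phenol triflation with a mild triflyl-transfer reagent under basic conditions, which should sulfonylate the only hydroxyl and leave the acid-sensitive chromene alkene and prenyl ether untouched.

Step 4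
Reactants: 9 2-(4-bromophenoxy)tetrahydro-2H-pyran (racemic); 10 vinylboronic acid pinacol ester; 8 2,2-dimethyl-7-(3-methylbut-2-enyloxy)-2H-chromen-5-yl trifluoromethanesulfonate
Product: 13 2-[2-[2,2-dimethyl-7-(3-methylbut-2-enyloxy)-2H-chromen-5-yl]-1-[4-(tetrahydro-2H-pyran-2-yloxy)phenyl]ethyl]-4,4,5,5-tetramethyl-1,3,2-dioxaborolane (mixture of two racemic diastereomers), via aryllithium 11 (not isolated), via vinylboron ate complex 12 (not isolated)
Conditions: 9 (1.3 equiv), t-BuLi (2.6 equiv), Et2O, −78 °C; 10 (1.3 equiv), −78 °C → rt; volatiles removed, THF; 8 (1.0 equiv), Pd(OAc)2 (3 mol%), 1,1'-bis(dicyclohexylphosphino)ferrocene (3.6 mol%), KOTf (2.6 equiv), 60 °C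
Reagents that add atoms: none
Why: Bromine–lithium exchange gives aryllithium 11, which adds to the boron of 10 to form the four-coordinate borate 12; zerovalent palladium inserts into the C5–O bond of triflate 8, the resulting cationic arylpalladium (divalent palladium with a triflate counter-ion) binds the vinyl group of 12, the aryl group shifts from boron to the boron-bearing carbon (Cβ–C1′) as palladium bonds to the terminal carbon, and reductive elimination forms C5–Cα. The closest known reaction type is the palladium-catalysed conjunctive cross-coupling of vinylboron ate complexes with aryl triflates by 1,2-metallate rearrangement. No ring is closed. The new stereocentre at Cβ is not controlled (achiral ligand) and, with the racemic acetal centre, should give a diastereomer mixture that is of no consequence because step 5 replaces boron by hydrogen. The step needs the metallate shift to outrun direct Suzuki-type transfer of vinyl or aryl from boron and β-hydride elimination, with the electrophile ending on the terminal carbon; this is secured by the triflate leaving group and KOTf as bromide scavenger (an open site on cationic palladium for the alkene), the wide-bite-angle chelating bisphosphine (fast reductive elimination), the electron-rich migrating aryl group and the polarisation of the palladium-bound vinylborate. The prenyl ether and the C3=C4 alkene should remain spectators, since neither is an electrophile for zerovalent palladium under these conditions and neither competes with the anionic borate for the cationic metal.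

Step 5
Reactants: 13 pinacol boronate from step 4
Product: 14 2-[4-[2-[2,2-dimethyl-7-(3-methylbut-2-enyloxy)-2H-chromen-5-yl]ethyl]phenoxy]tetrahydro-2H-pyran (racemic)
Conditions: TBAF·3H2O (3 equiv), toluene, 50 °C
Reagents that add atoms: none
Why: Fluoride-promoted protodeboronation of a benzylic boronic ester, in which fluoride binds boron and water cleaves the benzylic C–B bond of the borate with carbanion-like character stabilised by the adjacent aryl ring, while the acetal, the aryl ethers and both alkenes are inert to basic fluoride; the boron-bearing stereocentre disappears.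

Step 6
Reactants: 14 tetrahydropyranyl ether from step 5
Product: 15 4-[2-[2,2-dimethyl-7-(3-methylbut-2-enyloxy)-2H-chromen-5-yl]ethyl]phenol (target, achiral)
Conditions: PPTS (0.2 equiv), MeOH, 40 °C
Reagents that add atoms: none
Why: Acid-catalysed acetal exchange (tetrahydropyranyl ether cleavage), in which buffered pyridinium acid transfers the acetal to methanol at an acidity too low to ionise the prenyl aryl ether or protonate the chromene C3=C4 bond.

Compound list

1 | 2,4,6-trihydroxybenzaldehyde | O=Cc1c(O)cc(O)cc1O | starting material
2 | 1-bromo-3-methylbut-2-ene | CC(C)=CCBr | starting material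
3 | 2,6-dihydroxy-4-(3-methylbut-2-enyloxy)benzaldehyde | CC(C)=CCOc1cc(O)c(C=O)c(O)c1 | intermediate
4 | 2-methylprop-1-enylmagnesium bromide | CC(C)=C[Mg]Br | starting material
5 | 2-(1-hydroxy-3-methylbut-2-enyl)-5-(3-methylbut-2-enyloxy)benzene-1,3-diol (racemic, not isolated) | CC(C)=CCOc1cc(O)c(C(O)C=C(C)C)c(O)c1 | intermediate
6 | 3-hydroxy-2-(3-methylbut-2-enylidene)-5-(3-methylbut-2-enyloxy)cyclohexa-3,5-dien-1-one (not isolated) | CC(C)=CCOC1=CC(=O)C(=CC=C(C)C)C(O)=C1 | intermediate
7 | 2,2-dimethyl-7-(3-methylbut-2-enyloxy)-2H-chromen-5-ol | CC(C)=CCOc1cc(O)c2c(c1)OC(C)(C)C=C2 | intermediate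
8 | 2,2-dimethyl-7-(3-methylbut-2-enyloxy)-2H-chromen-5-yl trifluoromethanesulfonate | CC(C)=CCOc1cc(OS(=O)(=O)C(F)(F)F)c2c(c1)OC(C)(C)C=C2 | intermediate
9 | 2-(4-bromophenoxy)tetrahydro-2H-pyran (racemic) | Brc1ccc(OC2CCCCO2)cc1 | starting material
10 | vinylboronic acid pinacol ester (4,4,5,5-tetramethyl-2-vinyl-1,3,2-dioxaborolane) | C=CB1OC(C)(C)C(C)(C)O1 | starting material
11 | [4-(tetrahydro-2H-pyran-2-yloxy)phenyl]lithium (racemic, not isolated) | [Li]c1ccc(OC2CCCCO2)cc1 | intermediate
12 | lithium [4-(tetrahydro-2H-pyran-2-yloxy)phenyl](vinyl)(pinacolato)borate (racemic, not isolated) | [Li+].C=C[B-]1(c2ccc(OC3CCCCO3)cc2)OC(C)(C)C(C)(C)O1 | intermediate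
13 | 2-[2-[2,2-dimethyl-7-(3-methylbut-2-enyloxy)-2H-chromen-5-yl]-1-[4-(tetrahydro-2H-pyran-2-yloxy)phenyl]ethyl]-4,4,5,5-tetramethyl-1,3,2-dioxaborolane (both diastereomers, each racemic) | CC(C)=CCOc1cc(CC(B2OC(C)(C)C(C)(C)O2)c2ccc(OC3CCCCO3)cc2)c2c(c1)OC(C)(C)C=C2 | intermediate
14 | 2-[4-[2-[2,2-dimethyl-7-(3-methylbut-2-enyloxy)-2H-chromen-5-yl]ethyl]phenoxy]tetrahydro-2H-pyran (racemic) | CC(C)=CCOc1cc(CCc2ccc(OC3CCCCO3)cc2)c2c(c1)OC(C)(C)C=C2 | intermediate
15 | 4-[2-[2,2-dimethyl-7-(3-methylbut-2-enyloxy)-2H-chromen-5-yl]ethyl]phenol (achiral) | CC(C)=CCOc1cc(CCc2ccc(O)cc2)c2c(c1)OC(C)(C)C=C2 | target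

Total step count: 6.
Longest linear sequence: 6 steps (1 → 3 → 7 → 8 → 13 → 14 → 15); 9 and 10 are purchased and enter at step 4.

Steps most likely to fail

Step 4. The metallate shift may lose to direct transfer of aryl or vinyl from boron or to β-hydride elimination, residual bromide may block the cationic palladium, and oxidative addition to the electron-rich triflate may be slow. The fallback sets out from triflate 8 and builds the bridge by B-alkyl Suzuki–Miyaura coupling. Commercial 4-vinylphenyl acetate F1 is hydroborated with 9-borabicyclo[3.3.1]nonane (slight deficiency, THF, rt) to give 4-[2-(9-borabicyclo[3.3.1]nonan-9-yl)ethyl]phenyl acetate F2, and the borane is fully consumed before 8 is added, so the prenyl and chromene alkenes never meet it. Coupling of F2 with 8 (PdCl2(dppf), K3PO4, THF/DMF/H2O, 60 °C) should give 4-[2-[2,2-dimethyl-7-(3-methylbut-2-enyloxy)-2H-chromen-5-yl]ethyl]phenyl acetate F3, possibly partly hydrolysed already. Methanolysis (K2CO3, MeOH, rt) completes the ester cleavage, and the fallback comes back to the route at target 15.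

Step 2. Addition to the poorly soluble, deactivated bis-phenoxide of the aldehyde may stall, a second Grignard equivalent may add to a prematurely formed quinone methide, and the ionised intermediate may oligomerise. The fallback sets out from aldehyde 3 and masks the phenols first. Silylation (TBSCl, imidazole, DMF, rt) should give 2,6-bis(tert-butyldimethylsilyloxy)-4-(3-methylbut-2-enyloxy)benzaldehyde F4, which needs only a slight excess of 4 (1.3 equiv, THF, −78 → 0 °C) to give 1-[2,6-bis(tert-butyldimethylsilyloxy)-4-(3-methylbut-2-enyloxy)phenyl]-3-methylbut-2-en-1-ol F5. Desilylation (TBAF buffered with AcOH, THF, 0 °C) releases triol 5 in solution, and PPTS in CH2Cl2 closes the ring, so the fallback comes back to the route at chromenol 7.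

Step 5. Protonolysis of the C–B bond may be sluggish at a secondary benzylic carbon bearing an electron-rich aryl ring, and adventitious oxygen may oxidise the borate to the benzylic alcohol. The fallback sets out from boronate 13 and changes from polar to radical C–B cleavage. Phenyllithium (1.1 equiv, THF, −78 °C → rt) should give lithium phenyl borate F6 (the B-phenyl ate complex of 13). Irradiation with blue LEDs in MeOH/acetone with [Ir(dF(CF3)ppy)2(dtbbpy)]PF6 (2 mol%) and thiophenol then oxidises the borate by single-electron transfer, and the benzylic radical takes hydrogen from the thiol. The fallback comes back to the route at 14.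

Further compounds

F1 | step 4 | 4-vinylphenyl acetate | CC(=O)Oc1ccc(C=C)cc1
F2 | step 4 | 4-[2-(9-borabicyclo[3.3.1]nonan-9-yl)ethyl]phenyl acetate | CC(=O)Oc1ccc(CCB2C3CCCC2CCC3)cc1
F3 | step 4 | 4-[2-[2,2-dimethyl-7-(3-methylbut-2-enyloxy)-2H-chromen-5-yl]ethyl]phenyl acetate | CC(C)=CCOc1cc(CCc2ccc(OC(C)=O)cc2)c2c(c1)OC(C)(C)C=C2
F4 | step 2 | 2,6-bis(tert-butyldimethylsilyloxy)-4-(3-methylbut-2-enyloxy)benzaldehyde | CC(C)=CCOc1cc(O[Si](C)(C)C(C)(C)C)c(C=O)c(O[Si](C)(C)C(C)(C)C)c1
F5 | step 2 | 1-[2,6-bis(tert-butyldimethylsilyloxy)-4-(3-methylbut-2-enyloxy)phenyl]-3-methylbut-2-en-1-ol (racemic) | CC(C)=CCOc1cc(O[Si](C)(C)C(C)(C)C)c(C(O)C=C(C)C)c(O[Si](C)(C)C(C)(C)C)c1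
F6 | step 5 | lithium phenyl borate of 13 (B-phenyl ate complex, diastereomer mixture) | [Li+].CC(C)=CCOc1cc(CC(c2ccc(OC3CCCCO3)cc2)[B-]2(c3ccccc3)OC(C)(C)C(C)(C)O2)c2c(c1)OC(C)(C)C=C2
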